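**Plan**

1. Retrosynthesis: cut C12–C13 (butenolide off as 4-bromofuran-2(5H)-one); contract ring B by moving C6 from C7 back onto C9 (cyclobutanol C5–C6–C9–C10 with a 2-propenyl arm on C9); cut C9–C11 ([3,3]) and C8=C9 (aldol condensation); cut C5–C6 and C9–C10 (ketene [2+2]) to reach the ring A alkene.
2. Forward: ring A from actinol → C5=C10 alkene → cyclobutanone fused on C5–C10 → C9 made quaternary (alkenyl arm plus C11–C12 arm) → four-to-six ring expansion gives ring B with C8=C9 → C6 reset by oxidation/reduction → butenolide by sp3–sp2 coupling → desilylation.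
3. Enabling feature: ring B is a cyclohex-3-en-1-ol (C6 carbinol, C7 methylene, tetrasubstituted C8=C9) cis-fused to ring A at C5–C10, which is the product pattern of a 1,3-shift in a 2-alkenylcyclobutanol whose four-membered ring is C5–C6–C9–C10.
4. Stereochemistry: C2 from (4R,6R)-actinol; the cis C5/C10 fusion from suprafacial ketene addition anti to the pseudoaxial C4 methyl; C6 from hydride delivery to the convex face of the cis-fused decalone.

Key step: step 11

Remark: labdane numbering of the target is used for all intermediates (ring A = C1–C5 and C10; ring B = C5–C10; C17 = CH2O on C8; C11–C12 = chain; C13–C16 = butenolide). The SMILES is read as a cis-fused decalin (5-H and 10-CH3 on one face, 2-OH and 6-OH on the other; 2S,5R,6S,10S). (4R,6R)-Actinol, 1,3-dihydroxyacetone (sold as its dimer) and 4-bromofuran-2(5H)-one are taken as purchasable. TBS = tert-butyldimethylsilyl.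

**Route**

Step 1
Reactants: 1 (4R,6R)-4-hydroxy-2,2,6-trimethylcyclohexan-1-one (actinol)
Product: 2 (4R,6R)-4-[(tert-butyldimethylsilyl)oxy]-2,2,6-trimethylcyclohexan-1-one
Conditions: TBSCl, imidazole, DMF, 0 °C to rt
Reagents that add atoms: tert-butyldimethylsilyl chloride, CC(C)(C)[Si](C)(C)Cl
Why: Standard silyl ether formation on the only hydroxyl, which masks C2–OH against acylation in step 4 and is removed in the last step.

Step 2
Reactants: 2 silyl ether of actinol
Product: 3 (4R)-4-[(tert-butyldimethylsilyl)oxy]-2,6,6-trimethylcyclohex-1-en-1-yl trifluoromethanesulfonate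
Conditions: KN(SiMe3)2, THF, −78 to 0 °C; then PhNTf2, −78 °C to rt
Reagents that add atoms: N-phenylbis(trifluoromethanesulfonimide), O=S(=O)(N(c1ccccc1)S(=O)(=O)C(F)(F)F)C(F)(F)F
Why: Enol triflate formation: only the CH(CH3) carbon (C10) has an α-hydrogen because C4 is quaternary, so one enolate forms and is trapped on oxygen; the C10 stereocenter is erased on purpose.

Step 3
Reactants: 3 enol triflate
Product: 4 (R)-tert-butyldimethyl[(3,5,5-trimethylcyclohex-3-en-1-yl)oxy]silane (ring A alkene with C5=C10)
Conditions: Pd(OAc)2 (5 mol %), PPh3, HCO2H, Bu3N, DMF, 60 °C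
Reagents that add atoms: none
Why: Palladium-catalysed formate hydrogenolysis of an enol triflate replaces OTf by H without moving the double bond.

Step 4
Reactants: 4 ring A alkene
Product: 5 cis-fused 3-[(tert-butyldimethylsilyl)oxy]-8,8-dichloro-1,5,5-trimethylbicyclo[4.2.0]octan-7-one (C6 = C=O on C5; C9 = CCl2 on C10; four-membered ring on the OTBS face)
Conditions: Cl3CCOCl (slow addition), Zn–Cu couple, POCl3, Et2O, rt
Reagents that add atoms: trichloroacetyl chloride, O=C(Cl)C(Cl)(Cl)Cl
Why: Ketene–alkene [2+2] cycloaddition with dichloroketene made in the flask: the carbonyl carbon bonds to the less substituted C5 and CCl2 to C10, suprafacial addition fixes the cis fusion, and the ketene should approach anti to the pseudoaxial C4 methyl of the half-chair that keeps OTBS equatorial, i.e. on the face syn to OTBS.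

Step 5
Reactants: 5 dichlorocyclobutanone
Product: 6 cis-fused 3-[(tert-butyldimethylsilyl)oxy]-1,5,5-trimethylbicyclo[4.2.0]octan-7-one
Conditions: Zn dust, AcOH, rt
Reagents that add atoms: none
Why: Reductive dechlorination of an α,α-dichloroketone through its zinc enolate, with no stereocenter touched.

Step 6
Reactants: 7 1,3-dihydroxyacetone
Product: 8 1,3-bis[(tert-butyldimethylsilyl)oxy]propan-2-one
Conditions: TBSCl, imidazole, DMF, rt
Reagents that add atoms: tert-butyldimethylsilyl chloride, CC(C)(C)[Si](C)(C)Cl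
Why: Silylation of both primary hydroxyls of the keto form gives the C7–C8–C17 building block.

Step 7
Reactants: 6 cyclobutanone; 8 bis-silyloxyacetone
Product: 11 bis-silyl alkylidenecyclobutanone (new C9=C8 bond; C8 carries two CH2OTBS groups), via aldol adduct 9 (not isolated), via tertiary acetate 10 (not isolated)
Conditions: LiN(iPr)2, THF, −78 °C; CeCl3; then 8; then Ac2O, −78 to 0 °C; then DBU, rt
Reagents that add atoms: none
Why: Directed aldol condensation: kinetic deprotonation at the C9 methylene, a cerium enolate to suppress proton transfer to the enolisable ketone, in-flask acetylation to stop retro-aldol cleavage and E1cB loss of acetate give the tetrasubstituted enone, which has no E/Z issue because C8 carries two identical groups.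

Step 8
Reactants: 11 bis-silyl alkylidenecyclobutanone
Product: 12 mono-alcohol (one CH2OH and one CH2OTBS on C8; E/Z mixture)
Conditions: camphorsulfonic acid (10 mol %), MeOH/CH2Cl2, −10 °C, stopped at partial conversion
Reagents that add atoms: none
Why: Acid-catalysed methanolysis cleaves primary silyl ethers much faster than the secondary C2 ether and should attack first the allylic ether cis to the carbonyl (the other is shielded by quaternary C10); either geometric isomer serves because both leave one free CH2OH on C8.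

Step 9
Reactants: 12 mono-alcohol
Product: 15 C9-quaternary keto ester (C9 bears CH2CO2Et plus the 3-silyloxyprop-1-en-2-yl arm; C9 epimers), via mixed orthoester 13 (not isolated), via ketene acetal 14 (not isolated)
Conditions: MeC(OEt)3, EtCO2H (cat.), xylene, 140 °C, EtOH distilled off
Reagents that add atoms: triethyl orthoacetate, CCOC(C)(OCC)OCC
Why: Johnson–Claisen rearrangement: the chair [3,3] shift of the ketene acetal forms C9–C11, makes C9 quaternary, relieves the allylic strain of the tetrasubstituted enone and turns the former CH2OH carbon into the terminal =C7H2; the C9 configuration is irrelevant because C9 becomes sp2 in step 11.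

Step 10
Reactants: 15 keto ester
Product: 16 cyclobutanol diol (C6–OH and C12–OH; mixture at C6 and C9)
Conditions: LiAlH4, THF, 0 °C
Reagents that add atoms: none
Why: Hydride reduction of the cyclobutanone and the ethyl ester in one operation; the C6 configuration formed here is not used later.

Step 11
Reactants: 16 cyclobutanol diol
Product: 17 ring-expanded diol (cis-fused Δ8(9)-octalin; 6-OH epimers; 12-OH; 2- and 17-OTBS)
Conditions: KH (2.5 equiv), 18-crown-6, THF, 0 °C to rt; aq. NH4Cl
Reagents that add atoms: none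
Why: Deprotonation gives the dipotassium dialkoxide, and the oxyanion at C6 weakens the strained C6–C9 bond, which shifts [1,3] across the C9–C8=C7 unit so that C6 bonds to C7 and the double bond moves to C8=C9, either as a concerted suprafacial sigmatropic shift or through a tight aldehyde/allyl-anion pair that recombines at C7. The closest known reaction is the alkoxy-accelerated vinylcyclobutane rearrangement of 2-vinylcyclobutanol potassium salts to cyclohex-3-en-1-ols, which tolerates a fully substituted vinyl-bearing carbon and fused bicyclic frames. Ring B is not closed by a new cyclisation but arises from the four-membered ring C5–C6–C9–C10 by two-atom ring expansion (C7 and C8 inserted between C6 and C9; formally a 6-endo recombination at the allyl terminus), driven by release of about 26 kcal/mol of ring strain. C5 and C10 are untouched, so the cis fusion from step 4 is carried over; C9 becomes sp2, so all C9 epimers converge; the new C6 configuration is not relied on (the alkoxide is expected mainly on the convex face, 6β) and is reset in steps 13 and 15. The step needs the 1,3-shift to outrun O-to-O silyl migration and protonation of the allyl-anion component; this is secured by the absence of any C–H acid (C12 is carried as an alkoxide, not an ester), by the single alkenyl group on C9 (one regiochemistry) and by the absence of an alkenyl group on C6 (no oxy-Cope path).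

Step 12
Reactants: 17 ring-expanded diol
Product: 18 primary iodide (12-iodo; 6-OH epimers)
Conditions: I2 (1.05 equiv), PPh3, imidazole, CH2Cl2, 0 °C
Reagents that add atoms: iodine, II
Why: Appel-type iodination is selective for the unhindered primary C12 hydroxyl over the secondary C6 hydroxyl.

Step 13
Reactants: 18 primary iodide
Product: 19 C6-keto iodide
Conditions: Dess–Martin periodinane, pyridine, CH2Cl2, 0 °C to rt
Reagents that add atoms: none
Why: Dess–Martin oxidation under buffered, non-basic conditions gives the C6 ketone without moving C8=C9 into conjugation or epimerising C5, and converges both C6 epimers.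

Step 14
Reactants: 19 C6-keto iodide; 20 4-bromofuran-2(5H)-one
Product: 22 C6-keto butenolide, via alkylzinc iodide 21 (not isolated)
Conditions: Zn dust (activated by TMSCl and BrCH2CH2Br), LiCl, THF, 40 °C; then 20, Pd(OAc)2 (5 mol %), SPhos, THF, rt
Reagents that add atoms: none
Why: Direct zinc insertion into the primary iodide (ketone and silyl ethers tolerated) followed by Negishi sp3–sp2 coupling at the β-bromo position of the butenolide forms C12–C13.

Step 15
Reactants: 22 C6-keto butenolide
Product: 23 6α-alcohol (2- and 17-OTBS)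
Conditions: NaBH4, CeCl3·7H2O, MeOH, −78 °C
Reagents that add atoms: none
Why: Luche reduction: the cerium-activated ketone is reduced much faster than the butenolide, and hydride should add from the convex β face of the cis-fused decalone (the α face lies under ring A), which sets the concave 6α-hydroxyl with H6 cis to H5.

Step 16
Reactants: 23 bis-silyl ether
Product: 24 target triol
Conditions: HF·pyridine, pyridine, THF, 0 °C to rt
Reagents that add atoms: none
Why: Fluoride cleavage of both TBS ethers under weakly acidic conditions that leave the butenolide and the allylic alcohol intact.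

**Compound list**

1 | (4R,6R)-4-hydroxy-2,2,6-trimethylcyclohexan-1-one (actinol) | CC1(C)C[C@H](O)C[C@@H](C)C1=O | starting material
2 | (4R,6R)-4-[(tert-butyldimethylsilyl)oxy]-2,2,6-trimethylcyclohexan-1-one | CC1(C)C[C@H](O[Si](C)(C)C(C)(C)C)C[C@@H](C)C1=O | intermediate
3 | (4R)-4-[(tert-butyldimethylsilyl)oxy]-2,6,6-trimethylcyclohex-1-en-1-yl trifluoromethanesulfonate | CC1(C)C[C@H](O[Si](C)(C)C(C)(C)C)CC(C)=C1OS(=O)(=O)C(F)(F)F | intermediate
4 | (R)-tert-butyldimethyl[(3,5,5-trimethylcyclohex-3-en-1-yl)oxy]silane | CC1(C)C[C@H](O[Si](C)(C)C(C)(C)C)CC(C)=C1 | intermediate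
5 | cis-fused 3-[(tert-butyldimethylsilyl)oxy]-8,8-dichloro-1,5,5-trimethylbicyclo[4.2.0]octan-7-one, four-membered ring syn to OTBS | CC1(C)C[C@H](O[Si](C)(C)C(C)(C)C)C[C@]2(C)C(Cl)(Cl)C(=O)[C@H]12 | intermediate
6 | cis-fused 3-[(tert-butyldimethylsilyl)oxy]-1,5,5-trimethylbicyclo[4.2.0]octan-7-one | CC1(C)C[C@H](O[Si](C)(C)C(C)(C)C)C[C@]2(C)CC(=O)[C@H]12 | intermediate
7 | 1,3-dihydroxyacetone | OCC(=O)CO | starting material
8 | 1,3-bis[(tert-butyldimethylsilyl)oxy]propan-2-one | CC(C)(C)[Si](C)(C)OCC(=O)CO[Si](C)(C)C(C)(C)C | intermediate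
9 | aldol adduct: 8-{1,3-bis[(tert-butyldimethylsilyl)oxy]-2-hydroxypropan-2-yl} derivative of 6 | CC1(C)C[C@H](O[Si](C)(C)C(C)(C)C)C[C@]2(C)C(C(O)(CO[Si](C)(C)C(C)(C)C)CO[Si](C)(C)C(C)(C)C)C(=O)[C@H]12 | intermediate (not isolated)
10 | tertiary acetate of 9 | CC1(C)C[C@H](O[Si](C)(C)C(C)(C)C)C[C@]2(C)C(C(OC(C)=O)(CO[Si](C)(C)C(C)(C)C)CO[Si](C)(C)C(C)(C)C)C(=O)[C@H]12 | intermediate (not isolated)
11 | 8-{1,3-bis[(tert-butyldimethylsilyl)oxy]propan-2-ylidene}-3-[(tert-butyldimethylsilyl)oxy]-1,5,5-trimethylbicyclo[4.2.0]octan-7-one | CC1(C)C[C@H](O[Si](C)(C)C(C)(C)C)C[C@]2(C)C(=C(CO[Si](C)(C)C(C)(C)C)CO[Si](C)(C)C(C)(C)C)C(=O)[C@H]12 | intermediate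
12 | 8-{1-[(tert-butyldimethylsilyl)oxy]-3-hydroxypropan-2-ylidene}-3-[(tert-butyldimethylsilyl)oxy]-1,5,5-trimethylbicyclo[4.2.0]octan-7-one (E/Z mixture) | CC1(C)C[C@H](O[Si](C)(C)C(C)(C)C)C[C@]2(C)C(=C(CO)CO[Si](C)(C)C(C)(C)C)C(=O)[C@H]12 | intermediate
13 | mixed orthoester of 12 (CH2O–C(CH3)(OEt)2) | CC1(C)C[C@H](O[Si](C)(C)C(C)(C)C)C[C@]2(C)C(=C(COC(C)(OCC)OCC)CO[Si](C)(C)C(C)(C)C)C(=O)[C@H]12 | intermediate (not isolated)
14 | ketene acetal of 12 (CH2O–C(=CH2)OEt) | CC1(C)C[C@H](O[Si](C)(C)C(C)(C)C)C[C@]2(C)C(=C(COC(=C)OCC)CO[Si](C)(C)C(C)(C)C)C(=O)[C@H]12 | intermediate (not isolated)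
15 | ethyl 2-{3-[(tert-butyldimethylsilyl)oxy]-8-{3-[(tert-butyldimethylsilyl)oxy]prop-1-en-2-yl}-1,5,5-trimethyl-7-oxobicyclo[4.2.0]octan-8-yl}acetate (C9 epimers) | CC1(C)C[C@H](O[Si](C)(C)C(C)(C)C)C[C@]2(C)C(CC(=O)OCC)(C(=C)CO[Si](C)(C)C(C)(C)C)C(=O)[C@H]12 | intermediate
16 | 8-(2-hydroxyethyl)-8-{3-[(tert-butyldimethylsilyl)oxy]prop-1-en-2-yl}-3-[(tert-butyldimethylsilyl)oxy]-1,5,5-trimethylbicyclo[4.2.0]octan-7-ol (mixture at C6 and C9) | CC1(C)C[C@H](O[Si](C)(C)C(C)(C)C)C[C@]2(C)C(CCO)(C(=C)CO[Si](C)(C)C(C)(C)C)C(O)[C@H]12 | intermediate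
17 | cis-fused 2,17-bis[(tert-butyldimethylsilyl)oxy]-13,14,15,16-tetranorlabd-8-ene-6,12-diol (C6 epimers) | CC1(C)C[C@H](O[Si](C)(C)C(C)(C)C)C[C@]2(C)C(CCO)=C(CO[Si](C)(C)C(C)(C)C)CC(O)[C@H]12 | intermediate
18 | cis-fused 2,17-bis[(tert-butyldimethylsilyl)oxy]-12-iodo-13,14,15,16-tetranorlabd-8-en-6-ol (C6 epimers) | CC1(C)C[C@H](O[Si](C)(C)C(C)(C)C)C[C@]2(C)C(CCI)=C(CO[Si](C)(C)C(C)(C)C)CC(O)[C@H]12 | intermediate
19 | cis-fused 2,17-bis[(tert-butyldimethylsilyl)oxy]-12-iodo-13,14,15,16-tetranorlabd-8-en-6-one | CC1(C)C[C@H](O[Si](C)(C)C(C)(C)C)C[C@]2(C)C(CCI)=C(CO[Si](C)(C)C(C)(C)C)CC(=O)[C@H]12 | intermediate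
20 | 4-bromofuran-2(5H)-one | O=C1OCC(Br)=C1 | starting material
21 | alkylzinc iodide from 19 (C12–ZnI) | CC1(C)C[C@H](O[Si](C)(C)C(C)(C)C)C[C@]2(C)C(CC[Zn]I)=C(CO[Si](C)(C)C(C)(C)C)CC(=O)[C@H]12 | intermediate (not isolated)
22 | cis-fused 2,17-bis[(tert-butyldimethylsilyl)oxy]-6-oxolabda-8,13-dien-15,16-olide | CC1(C)C[C@H](O[Si](C)(C)C(C)(C)C)C[C@]2(C)C(CCC3=CC(=O)OC3)=C(CO[Si](C)(C)C(C)(C)C)CC(=O)[C@H]12 | intermediate
23 | cis-fused 2,17-bis[(tert-butyldimethylsilyl)oxy]-6α-hydroxylabda-8,13-dien-15,16-olide | CC1(C)C[C@H](O[Si](C)(C)C(C)(C)C)C[C@]2(C)C(CCC3=CC(=O)OC3)=C(CO[Si](C)(C)C(C)(C)C)C[C@H](O)[C@H]12 | intermediate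
24 | (2S,5R,6S,10S)-2,6,17-trihydroxylabda-8,13-dien-15,16-olide (5,10-cis) | CC1(C)C[C@H](O)C[C@]2(C)C(CCC3=CC(=O)OC3)=C(CO)C[C@H](O)[C@H]12 | target

**Step count and risks**

Total steps: 16. Longest linear sequence: 15 (steps 1–5 and 7–16; step 6 is a one-step side branch).

Most likely to fail:

1. Step 11. The accelerating C6 oxyanion may be quenched by silyl migration from the C17 ether, or the heterolysed aldehyde/allyl-anion pair may undergo proton transfer instead of recombining. Fallback: it sets out from 15 and avoids the anion altogether. Direct irradiation (about 300 nm, benzene) should cause α-cleavage of the C6–C9 bond of this β,γ-unsaturated ketone and recombination of the acyl radical at C7 (photochemical 1,3-acyl shift) to give the ring-expanded keto ester F1. LiAlH4 (THF, 0 °C) then reduces the ester and, from the convex face, the C6 ketone. The route is rejoined at 17 (as its 6α epimer).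

2. Step 9. The [3,3] shift may be too slow at a fully substituted, acyl-bearing terminus next to quaternary C10, and the allylic silyl ether may be lost under acid at 140 °C. Fallback: it sets out from 12 and builds C9–C11 by enolate alkylation instead of a sigmatropic shift. CBr4/PPh3 should give the allylic bromide F2. Zn/AcOH should reduce this vinylogous α-bromo ketone to the zinc dienolate, which protonates at C9 to give the deconjugated 2-alkenyl ketone F3. KN(SiMe3)2 (THF, −78 °C) then ethyl bromoacetate should alkylate the extended enolate at C9. The route is rejoined at 15.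

3. Step 8. The two primary allylic silyl ethers may not be told apart, so over-cleavage to the diol competes. Fallback: it sets out from 6 and differentiates the two arms by mono-protection instead of mono-deprotection. The cerium enolate of 6 is added to 2,2-dimethyl-1,3-dioxan-5-one to give the aldol adduct F4, which is acetylated in the flask to the tertiary acetate F5 and eliminated with DBU to the acetonide enone F6. Pyridinium p-toluenesulfonate in MeOH should free the diol F7. One equivalent of NaH followed by TBSCl (monoalkoxide protocol) should silylate one hydroxyl only. The route is rejoined at 12.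

**Further compounds**

F1 | step 11 | cis-fused ethyl 2,17-bis[(tert-butyldimethylsilyl)oxy]-6-oxo-13,14,15,16-tetranorlabd-8-en-12-oate | CC1(C)C[C@H](O[Si](C)(C)C(C)(C)C)C[C@]2(C)C(CC(=O)OCC)=C(CO[Si](C)(C)C(C)(C)C)CC(=O)[C@H]12
F2 | step 9 | allylic bromide from 12 (CH2Br and CH2OTBS on C8; E/Z mixture) | CC1(C)C[C@H](O[Si](C)(C)C(C)(C)C)C[C@]2(C)C(=C(CBr)CO[Si](C)(C)C(C)(C)C)C(=O)[C@H]12
F3 | step 9 | deconjugated ketone: 8-{3-[(tert-butyldimethylsilyl)oxy]prop-1-en-2-yl}-3-[(tert-butyldimethylsilyl)oxy]-1,5,5-trimethylbicyclo[4.2.0]octan-7-one | CC1(C)C[C@H](O[Si](C)(C)C(C)(C)C)C[C@]2(C)C(C(=C)CO[Si](C)(C)C(C)(C)C)C(=O)[C@H]12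
F4 | step 8 | aldol adduct of 6 with 2,2-dimethyl-1,3-dioxan-5-one | CC1(C)C[C@H](O[Si](C)(C)C(C)(C)C)C[C@]2(C)C(C3(O)COC(C)(C)OC3)C(=O)[C@H]12
F5 | step 8 | tertiary acetate of F4 | CC1(C)C[C@H](O[Si](C)(C)C(C)(C)C)C[C@]2(C)C(C3(OC(C)=O)COC(C)(C)OC3)C(=O)[C@H]12
F6 | step 8 | acetonide enone: 8-(2,2-dimethyl-1,3-dioxan-5-ylidene)-3-[(tert-butyldimethylsilyl)oxy]-1,5,5-trimethylbicyclo[4.2.0]octan-7-one | CC1(C)C[C@H](O[Si](C)(C)C(C)(C)C)C[C@]2(C)C(=C3COC(C)(C)OC3)C(=O)[C@H]12
F7 | step 8 | diol: 8-(1,3-dihydroxypropan-2-ylidene)-3-[(tert-butyldimethylsilyl)oxy]-1,5,5-trimethylbicyclo[4.2.0]octan-7-one | CC1(C)C[C@H](O[Si](C)(C)C(C)(C)C)C[C@]2(C)C(=C(CO)CO)C(=O)[C@H]12
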